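**Retrosynthetic overview** (carotenoid numbering, ring end unprimed; the target is (6S)-ε,ψ-carotene, all-E)
- The plan rests on the one ring (C1–C6). Its C1–C6 bond, the C6 stereocentre (S) and the C4=C5 olefin are the marks of a proton-started closure of an open head-to-tail C10 chain (H+ to C2, C6 to C1, H-4 lost). This closure is run on geranyl acetate with a chiral tin-bound naphthol acid, and the ring is made first.
- C7=C8 is the last skeletal bond: Julia–Kocienski union of the ring C10 phenyltetrazolyl sulfone (C1–C7) with the C30 polyenal (C8–C1'), then E/Z equilibration.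
- Sulfone ⇐ (S)-α-cyclogeraniol (Mitsunobu thioether, oxidation) ⇐ (S)-α-cyclogeranyl acetate ⇐ geranyl acetate.
- C30 polyenal ⇐ C27 enal (C3 Wittig) ⇐ C25 aldehyde (C2 Wittig) ⇐ open-chain C15 phosphonium salt (pseudoionone + vinyl Grignard) + C10 dialdehyde.

Key step: step 1

Remark 1: the (R)-ligand is assumed to select the chair fold that gives 6S (the fold that leads to 5α-H ring A in steroid-type closures); if the sense proves opposite, the (S)-ligand is used and nothing else changes.
Remark 2: pseudoionone is used as the (3E,5E)-isomer; a 5Z content of commercial material would be removed when phosphonium salt 9 is crystallised.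

**Route**

Step 1
Reactants: 1 geranyl acetate
Product: 2 (S)-α-cyclogeranyl acetate
Conditions: (R)-2'-methoxy-1,1'-binaphthalen-2-ol·SnCl4 (premixed 1:1, 1.5 equiv), toluene, −78 °C, 2 d; Et3N/MeOH quench at −78 °C; AgNO3–SiO2 chromatography
Reagents that add atoms: none
Why: Proposed new method: the naphthol OH, acidified by tin, should protonate the electron-rich terminal C1=C2 olefin at C2 (the C5=C6 olefin is deactivated by its allylic acetoxy group), and as the proton arrives C6 bonds to C1 anti to it through a chair fold, leaving a tertiary C5 cation that the tin naphtholate deprotonates at C4, so the acid is returned. The closest known reactions are the protonative cyclisations of geranyl aryl ethers and homogeranyl arenes with SnCl4–binaphthol monoether acids, which end in an aryl or hydroxyl trap, and the racemic superacid cyclisation of geranyl and farnesyl acetates to α-cyclogeranyl and drimenyl acetates, which ends by proton loss; joining the chiral proton source to an olefinic ending is the new part. The ring closes in the 6-endo-trig mode with respect to the C5=C6 nucleophile. The only new stereocentre, C6, is set by the reagent: by protonating one face of C1=C2 the chiral acid picks one of the two mirror-image chair folds, and that fold fixes which face of C5=C6 bonds to C1. The step needs loss of H-4 in preference to H-6 and to a C18 methyl hydrogen: H-6 is flanked by quaternary C1 and the CH2OAc group, the exocyclic isomer keeps C6 and is separated on AgNO3–silica instead of being isomerised by acid, and at −78 °C the hindered ring olefin should not be re-protonated by the bulky acid, so C6 is not scrambled through the tetrasubstituted isomer.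

Step 2
Reactants: 2 (S)-α-cyclogeranyl acetate
Product: 3 (S)-α-cyclogeraniol
Conditions: K2CO3 (0.3 equiv), MeOH, rt
Reagents that add atoms: none
Why: Base-catalysed transesterification (methanolysis) frees the primary alcohol, and C6 bears no acidifying group, so its configuration is untouched.

Step 3
Reactants: 3 (S)-α-cyclogeraniol; 4 1-phenyl-1H-tetrazole-5-thiol
Product: 5 1-phenyl-5-({[(1S)-2,6,6-trimethylcyclohex-2-en-1-yl]methyl}sulfanyl)-1H-tetrazole
Conditions: PPh3, DIAD, THF, 0 °C → rt
Reagents that add atoms: none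
Why: Mitsunobu thioetherification, in which the acidic tetrazole thiol displaces the alkoxyphosphonium group at primary C7 by SN2, one carbon away from C6, which is not affected.

Step 4
Reactants: 5 phenyltetrazolyl sulfide
Product: 6 1-phenyl-5-({[(1S)-2,6,6-trimethylcyclohex-2-en-1-yl]methyl}sulfonyl)-1H-tetrazole
Conditions: (NH4)6Mo7O24·4H2O (10 mol %), 30% H2O2 (5 equiv), EtOH, 0 °C → rt; recrystallise
Reagents that add atoms: hydrogen peroxide, OO
Why: Molybdate-catalysed peroxide oxidation of the sulfide through the sulfoxide to the sulfone should, unlike a peracid, spare the trisubstituted ring olefin, and recrystallising 6 should raise its enantiomeric purity before the coupling.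

Step 5
Reactants: 7 pseudoionone
Product: 8 vinylpseudoionol (racemic)
Conditions: CH2=CHMgBr, THF, −20 → 0 °C; then H2O
Reagents that add atoms: vinylmagnesium bromide, C=C[Mg]Br
Why: Grignard 1,2-addition to the methyl ketone of the dienone gives the tertiary allylic alcohol, whose stereocentre is removed in step 6.

Step 6
Reactants: 8 vinylpseudoionol
Product: 9 [(2E,4E,6E)-3,7,11-trimethyldodeca-2,4,6,10-tetraen-1-yl]triphenylphosphonium bromide
Conditions: PPh3·HBr, MeOH, 0 °C → rt; crystallise
Reagents that add atoms: triphenylphosphine hydrobromide, [Br-].c1ccc(cc1)[PH+](c1ccccc1)c1ccccc1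
Why: Phosphonium salt formation with allylic transposition: the tertiary allylic alcohol ionises under acid and PPh3 attacks the unhindered terminus, giving the primary salt with the new C9'=C10' bond mainly E, and crystallisation removes Z-isomers.

Step 7
Reactants: 9 open-chain C15 phosphonium bromide; 10 (2E,4E,6E)-2,7-dimethylocta-2,4,6-trienedial
Product: 12 C25 aldehyde (aldehyde carbon C12; all-E), via phosphorus ylide 11 (not isolated)
Conditions: NaOMe, CH2Cl2/MeOH, 10 (3 equiv), 0 °C → rt; then heptane, 80 °C; crystallise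
Reagents that add atoms: none
Why: Wittig olefination in which the conjugated ylide takes one formyl group of the dialdehyde used in excess (the mono-adduct is a longer, less electrophilic polyenal), and heating converts the hindered Z-isomer at the new C11'=C12' bond into the E-form.

Step 8
Reactants: 12 C25 aldehyde
Product: 14 C27 enal (aldehyde carbon C10; all-E), via vinyl dioxolane 13 (not isolated)
Conditions: (1,3-dioxolan-2-ylmethyl)triphenylphosphonium bromide, KOtBu, THF, 0 °C → rt; then 1 M HCl, THF, rt
Reagents that add atoms: (1,3-dioxolan-2-ylmethyl)triphenylphosphonium bromide, [Br-].C1COC(C[P+](c2ccccc2)(c2ccccc2)c2ccccc2)O1; water, O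
Why: Wittig two-carbon homologation with an acetal-masked formylmethylene ylide, then acid hydrolysis of the vinylogous acetal, which also brings the new C11=C12 bond to E; the mask prevents the repeated homologation that a free formyl ylide would cause.

Step 9
Reactants: 14 C27 enal
Product: 15 C30 polyenal (aldehyde carbon C8; all-E)
Conditions: Ph3P=C(CH3)CHO, toluene, 70 °C
Reagents that add atoms: 2-(triphenylphosphoranylidene)propanal, CC(C=O)=P(c1ccccc1)(c1ccccc1)c1ccccc1
Why: Wittig olefination with a stabilised ylide, E-selective for the new trisubstituted C9=C10 bond, and the α-methyl enal formed is less reactive than 14, so only one C3 unit is added.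

Step 10
Reactants: 6 ring C10 phenyltetrazolyl sulfone; 15 C30 polyenal
Product: 17 (6S)-ε,ψ-carotene as 7E/7Z mixture, via potassium sulfonyl carbanion 16 (not isolated)
Conditions: KN(SiMe3)2, THF, −78 °C; then 15, −78 °C → rt
Reagents that add atoms: none
Why: Julia–Kocienski olefination, in which the C7 carbanion adds to the aldehyde and Smiles rearrangement with loss of SO2 and the tetrazololate forms C7=C8; C6–H is not acidic under these conditions, so the stereocentre is kept.

Step 11
Reactants: 17 (6S)-ε,ψ-carotene as 7E/7Z mixture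
Product: 18 (6S)-ε,ψ-carotene (all-E, target)
Conditions: I2 (1 mol %), heptane/CH2Cl2, diffuse light, rt, short time; crystallise
Reagents that add atoms: none
Why: Iodine-catalysed E/Z isomerisation (reversible iodine-atom addition to the polyene) should relieve the hindered 7Z bond, and it is run as a slurry so that the least soluble all-E isomer crystallises and draws the equilibrium, while the short exposure keeps scrambling of the C5'=C6' bond minor; the isolated ring olefin and C6 take no part.

**Compound list**

1 | geranyl acetate, (2E)-3,7-dimethylocta-2,6-dien-1-yl acetate | CC(=O)OC/C=C(C)/CCC=C(C)C | starting material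
2 | (S)-α-cyclogeranyl acetate, [(1S)-2,6,6-trimethylcyclohex-2-en-1-yl]methyl acetate | CC(=O)OC[C@@H]1C(C)=CCCC1(C)C | intermediate
3 | (S)-α-cyclogeraniol, [(1S)-2,6,6-trimethylcyclohex-2-en-1-yl]methanol | OC[C@@H]1C(C)=CCCC1(C)C | intermediate
4 | 1-phenyl-1H-tetrazole-5-thiol | Sc1nnnn1-c1ccccc1 | starting material
5 | 1-phenyl-5-({[(1S)-2,6,6-trimethylcyclohex-2-en-1-yl]methyl}sulfanyl)-1H-tetrazole | C(Sc1nnnn1-c1ccccc1)[C@@H]1C(C)=CCCC1(C)C | intermediate
6 | 1-phenyl-5-({[(1S)-2,6,6-trimethylcyclohex-2-en-1-yl]methyl}sulfonyl)-1H-tetrazole | O=S(=O)(C[C@@H]1C(C)=CCCC1(C)C)c1nnnn1-c1ccccc1 | intermediate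
7 | pseudoionone, (3E,5E)-6,10-dimethylundeca-3,5,9-trien-2-one | CC(=O)/C=C/C=C(C)/CCC=C(C)C | starting material
8 | vinylpseudoionol, (4E,6E)-3,7,11-trimethyldodeca-1,4,6,10-tetraen-3-ol, racemic | C=CC(C)(O)/C=C/C=C(C)/CCC=C(C)C | intermediate
9 | [(2E,4E,6E)-3,7,11-trimethyldodeca-2,4,6,10-tetraen-1-yl]triphenylphosphonium bromide | [Br-].CC(C)=CCC/C(C)=C/C=C/C(C)=C/C[P+](c1ccccc1)(c1ccccc1)c1ccccc1 | intermediate
10 | (2E,4E,6E)-2,7-dimethylocta-2,4,6-trienedial | O=C/C(C)=C/C=C/C=C(C)/C=O | starting material
11 | [(2E,4E,6E)-3,7,11-trimethyldodeca-2,4,6,10-tetraen-1-ylidene]triphenylphosphorane, formed in the flask | CC(C)=CCC/C(C)=C/C=C/C(C)=C/C=P(c1ccccc1)(c1ccccc1)c1ccccc1 | intermediate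
12 | C25 aldehyde, (2E,4E,6E,8E,10E,12E,14E)-2,7,11,15,19-pentamethylicosa-2,4,6,8,10,12,14,18-octaenal | CC(C)=CCC/C(C)=C/C=C/C(C)=C/C=C/C(C)=C/C=C/C=C(C)/C=O | intermediate
13 | 2-[(3E,5E,7E,9E,11E,13E,15E)-3,8,12,16,20-pentamethylhenicosa-1,3,5,7,9,11,13,15,19-nonaen-1-yl]-1,3-dioxolane, 1E/1Z mixture, formed in the flask | CC(C)=CCC/C(C)=C/C=C/C(C)=C/C=C/C(C)=C/C=C/C=C(C)/C=CC1OCCO1 | intermediate
14 | C27 enal, (2E,4E,6E,8E,10E,12E,14E,16E)-4,9,13,17,21-pentamethyldocosa-2,4,6,8,10,12,14,16,20-nonaenal | CC(C)=CCC/C(C)=C/C=C/C(C)=C/C=C/C(C)=C/C=C/C=C(C)/C=C/C=O | intermediate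
15 | C30 polyenal, (2E,4E,6E,8E,10E,12E,14E,16E,18E)-2,6,11,15,19,23-hexamethyltetracosa-2,4,6,8,10,12,14,16,18,22-decaenal | CC(C)=CCC/C(C)=C/C=C/C(C)=C/C=C/C(C)=C/C=C/C=C(C)/C=C/C=C(C)/C=O | intermediate
16 | potassium salt of the C7 carbanion of sulfone 6, formed in the flask | [K+].O=S(=O)([CH-][C@@H]1C(C)=CCCC1(C)C)c1nnnn1-c1ccccc1 | intermediate
17 | (6S)-ε,ψ-carotene, mixture of 7E and 7Z isomers | CC(C)=CCC/C(C)=C/C=C/C(C)=C/C=C/C(C)=C/C=C/C=C(C)/C=C/C=C(C)/C=C[C@@H]1C(C)=CCCC1(C)C | intermediate
18 | (6S)-ε,ψ-carotene, all-E | CC(C)=CCC/C(C)=C/C=C/C(C)=C/C=C/C(C)=C/C=C/C=C(C)/C=C/C=C(C)/C=C/[C@@H]1C(C)=CCCC1(C)C | target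

**Step count and risks**

Total: 11 steps. Longest linear sequence: 7 steps (5, 6, 7, 8, 9, 10, 11 from pseudoionone); the ring branch runs 1, 2, 3, 4, then 10 and 11 (6 steps).

Steps most likely to fail:

1. Step 1 (proposed new method). What may go wrong:
   - capture of the C5 cation by the acetate carbonyl or by chloride instead of loss of H-4;
   - unselective proton loss, part of it towards the tetrasubstituted olefin, which erases C6;
   - weak enantioface discrimination if the ester competes with the ligand for tin;
   - ionisation of the allylic acetate by the Lewis acid.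

   Fallback (known chemistry, resolution in place of asymmetric induction): it sets out from 1 and comes back at 6. An achiral superacid (ClSO3H, 2-nitropropane, −78 °C) closes the ring to racemic α-cyclogeranyl acetate F1. K2CO3/MeOH gives racemic α-cyclogeraniol F2, the Mitsunobu reaction with 4 gives the racemic phenyltetrazolyl sulfide F3, and molybdate/H2O2 oxidation gives the racemic phenyltetrazolyl sulfone F4. Preparative chromatography on a chiral stationary phase separates the enantiomers, and the S-enantiomer is 6.

2. Step 10. What may go wrong: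
   - slow addition of the hindered, β-branched carbanion to the long polyenal;
   - vinylogous deprotonation of the polyenal by the carbanion or by residual base;
   - a Z-rich C7=C8 bond at the end of the chromophore that resists clean equilibration.

   Fallback (the sulfone meets a small aldehyde and the carotene is closed at a central bond): it sets out from 6 and 12 and comes back at 18. The carbanion of 6 (KN(SiMe3)2, THF, −78 °C) is olefinated with ethyl (E)-3-methyl-4-oxobut-2-enoate to give ethyl (2E,4E)-3-methyl-5-[(1S)-2,6,6-trimethylcyclohex-2-en-1-yl]penta-2,4-dienoate F5, on which a 7Z isomer can be removed by chromatography. iBu2AlH gives the dienol F6 and PPh3·HBr gives the ring C15 phosphonium bromide F7. A Wittig reaction of F7 with the C25 aldehyde 12 (NaOMe, CH2Cl2/MeOH) forms C11=C12 and gives (6S)-ε,ψ-carotene as an 11E/11Z mixture F8. Heating in heptane followed by the iodine treatment and crystallisation of step 11 turns F8 into 18. Steps 8 and 9 are then not needed.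

3. Step 8. What may go wrong:
   - deprotonation of remote methyl groups of the polyenal by the basic ylide;
   - incomplete acetal hydrolysis;
   - acid-induced degradation or E/Z scrambling of the polyene.

   Fallback (ester homologation and redox adjustment in place of the masked formyl ylide): it sets out from 12 and comes back at 14. A Horner–Wadsworth–Emmons reaction with triethyl phosphonoacetate (NaH, THF) gives the C27 ethyl ester F9. iBu2AlH (CH2Cl2, −78 °C) gives the C27 allylic alcohol F10, and MnO2 (CH2Cl2, rt) oxidises it to 14.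

**Further compounds**

F1 | step 1 | racemic α-cyclogeranyl acetate | CC(=O)OCC1C(C)=CCCC1(C)C
F2 | step 1 | racemic α-cyclogeraniol | OCC1C(C)=CCCC1(C)C
F3 | step 1 | racemic 1-phenyl-5-{[(2,6,6-trimethylcyclohex-2-en-1-yl)methyl]sulfanyl}-1H-tetrazole | C(Sc1nnnn1-c1ccccc1)C1C(C)=CCCC1(C)C
F4 | step 1 | racemic 1-phenyl-5-{[(2,6,6-trimethylcyclohex-2-en-1-yl)methyl]sulfonyl}-1H-tetrazole | O=S(=O)(CC1C(C)=CCCC1(C)C)c1nnnn1-c1ccccc1
F5 | step 10 | ethyl (2E,4E)-3-methyl-5-[(1S)-2,6,6-trimethylcyclohex-2-en-1-yl]penta-2,4-dienoate | CCOC(=O)/C=C(C)/C=C/[C@@H]1C(C)=CCCC1(C)C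
F6 | step 10 | (2E,4E)-3-methyl-5-[(1S)-2,6,6-trimethylcyclohex-2-en-1-yl]penta-2,4-dien-1-ol | OC/C=C(C)/C=C/[C@@H]1C(C)=CCCC1(C)C
F7 | step 10 | {(2E,4E)-3-methyl-5-[(1S)-2,6,6-trimethylcyclohex-2-en-1-yl]penta-2,4-dien-1-yl}triphenylphosphonium bromide | [Br-].c1ccc(cc1)[P+](c1ccccc1)(c1ccccc1)C/C=C(C)/C=C/[C@@H]1C(C)=CCCC1(C)C
F8 | step 10 | (6S)-ε,ψ-carotene, mixture of 11E and 11Z isomers | CC(C)=CCC/C(C)=C/C=C/C(C)=C/C=C/C(C)=C/C=C/C=C(\C)C=C/C=C(C)/C=C/[C@@H]1C(C)=CCCC1(C)C
F9 | step 8 | ethyl (2E,4E,6E,8E,10E,12E,14E,16E)-4,9,13,17,21-pentamethyldocosa-2,4,6,8,10,12,14,16,20-nonaenoate | CC(C)=CCC/C(C)=C/C=C/C(C)=C/C=C/C(C)=C/C=C/C=C(C)/C=C/C(=O)OCC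
F10 | step 8 | (2E,4E,6E,8E,10E,12E,14E,16E)-4,9,13,17,21-pentamethyldocosa-2,4,6,8,10,12,14,16,20-nonaen-1-ol | CC(C)=CCC/C(C)=C/C=C/C(C)=C/C=C/C(C)=C/C=C/C=C(C)/C=C/CO
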